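**Plan** (carotenoid numbering: ring C1–C6 with C1 = CMe2, C3 = CHOH, C5 = C(Me)=, C6 = CH; chain C7 to C8' = CHO)
1. Retrosynthesis: C7=C8 is cut first (Julia–Kocienski), giving a C10 ring sulfone and all-E C20 crocetindialdehyde; then the ring bonds C2–C3 and C1–C6 are cut together ([4+2]).
2. Enabling feature: ring atoms C3–C4=C5–C6 carry O on C3 and C7 on C6, cis-1,4 across the C4=C5 bond. They are C6–C5=C4–C3 of a 4-methyl-2-pyranone whose O1–C2(=O) unit becomes the C3–O bond and C7; C1(Me)2–C2H2 is isobutylene, which has no endo/exo issue.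
3. Forward: the pyranone, with a removable 3-allyloxycarbonyl helper, is made from diallyl malonate, acetone and DMF dimethyl acetal. A Cu–bis(oxazoline)-catalysed inverse-demand Diels–Alder reaction closes the only carbocycle as a 2-oxabicyclo[2.2.2]octenone. The helper ester is removed (deallylation, Barton decarboxylation) and the lactone bridge is cleaved with LiAlH4.
4. Chain: the primary C7–OH becomes a phenyltetrazolyl sulfone (Mitsunobu, silylation of C3–OH, oxidation), which is olefinated with the C20 dialdehyde and desilylated.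
5. Stereochemistry: C3 and C6 both arise in the cycloaddition, cis through the lactone bridge and in absolute sense from the chiral ligand. The bridge holds C6 during helper removal; chain geometry comes from the all-E dialdehyde and the E-selective olefination.

Key step: step 3

Remark: crocetindialdehyde 16, the C20 dialdehyde of industrial carotenoid synthesis, is taken as purchasable.
Remark: the (S,S)-ligand is assumed to give the (1S,4R) adduct; the sense of induction has to be confirmed on the first run, and the equally available (R,R)-ligand is used if it is opposite.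

**Step 1**
Reactants: 1 diallyl malonate; 2 acetone
Product: 3 diallyl 2-(propan-2-ylidene)malonate
Conditions: Ac2O, ZnCl2 (15 mol %), neat, reflux
Reagents that add atoms: none
Why: Knoevenagel condensation of the malonate with acetone, driven by acetic anhydride as water scavenger, as is standard for dialkyl isopropylidenemalonates; no stereocentre is formed.

**Step 2**
Reactants: 3 diallyl 2-(propan-2-ylidene)malonate
Product: 5 prop-2-en-1-yl 4-methyl-2-oxo-2H-pyran-3-carboxylate, via dienamine 4 (not isolated)
Conditions: Me2NCH(OMe)2 (1.1 equiv), toluene, 100 °C; concentrate; AcOH–H2O 4:1, 70 °C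
Reagents that add atoms: N,N-dimethylformamide dimethyl acetal, COC(OC)N(C)C; water, O
Why: vinylogous aminomethylenation of the acidic gamma-methyl group gives the push–pull dienamine, which in aqueous acid is hydrolysed at the enamine carbon and lactonises onto the cis ester with loss of allyl alcohol, the known route from alkylidene malonates to 4-substituted 2-oxo-2H-pyran-3-carboxylates; no stereocentre is formed.

**Step 3**
Reactants: 5 prop-2-en-1-yl 4-methyl-2-oxo-2H-pyran-3-carboxylate; 6 isobutylene (2-methylpropene)
Product: 7 prop-2-en-1-yl (1S,4R)-5,8,8-trimethyl-3-oxo-2-oxabicyclo[2.2.2]oct-5-ene-4-carboxylate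
Conditions: Cu(OTf)2 (10 mol %), 2,2'-(propane-2,2-diyl)bis[(4S)-4-tert-butyl-4,5-dihydro-1,3-oxazole] (11 mol %), 4 Å molecular sieves, isobutylene (10 equiv, condensed), CH2Cl2, sealed tube, −20 °C → rt
Reagents that add atoms: none
Why: Proposed new method: divalent copper chelates the lactone and ester carbonyls of 5 and lowers its LUMO, so that isobutylene adds in an asynchronous inverse-electron-demand [4+2] cycloaddition in which its CH2 terminus bonds first to the electrophilic C6 of the pyranone and the developing tertiary cation then closes on the malonate-type C3. The closest known reaction type is the bis(oxazoline)–Cu(OTf)2-catalysed inverse-demand Diels–Alder reaction of 3-alkoxycarbonyl-2-pyranones with enol ethers and styrene-type alkenes, extended here to an unactivated 1,1-dialkyl alkene whose nucleophilicity lies between those of styrene and enol ethers. The carbocycle is closed by an intermolecular [4+2] (two sigma bonds, suprafacial on both partners), which leaves the pyranone O1–C2 unit as the two-atom lactone bridge of a 2-oxabicyclo[2.2.2]octene. The two new stereocentres are the bridgeheads: their relative configuration (the later cis 3-OH/6-C7 pair) is fixed by the bicycle itself, and their absolute configuration by the tert-butyl groups of the C2-symmetric ligand, which shield one face of the chelated planar diene. The step needs regioselectivity (CMe2 next to the carbonyl-bearing bridgehead), which follows from the polarisation of both partners and the tertiary-cation character of the transition state; endo/exo selectivity does not arise because each alkene terminus carries two identical substituents. The low temperature keeps the adduct from losing CO2 by retro-[4+2].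

**Step 4**
Reactants: 7 prop-2-en-1-yl (1S,4R)-5,8,8-trimethyl-3-oxo-2-oxabicyclo[2.2.2]oct-5-ene-4-carboxylate
Product: 8 (1S,4R)-5,8,8-trimethyl-3-oxo-2-oxabicyclo[2.2.2]oct-5-ene-4-carboxylic acid
Conditions: Pd(PPh3)4 (5 mol %), PhNHMe (3 equiv), THF, rt
Reagents that add atoms: none
Why: Tsuji–Trost deallylation: zerovalent palladium should ionise the unhindered allyl ester much faster than the bridgehead allylic lactone C–O bond (trisubstituted alkene flanked by quaternary carbons), N-methylaniline traps the allyl unit without opening the lactone, and the bridgehead acid cannot decarboxylate through an enol; the stereocentres are untouched.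

**Step 5**
Reactants: 8 (1S,4R)-5,8,8-trimethyl-3-oxo-2-oxabicyclo[2.2.2]oct-5-ene-4-carboxylic acid
Product: 11 (1S,4R)-5,8,8-trimethyl-2-oxabicyclo[2.2.2]oct-5-en-3-one, via acid chloride 9 (not isolated), via Barton ester 10 (not isolated)
Conditions: (COCl)2, DMF (cat.), CH2Cl2, 0 °C → rt; concentrate; sodium 1-oxidopyridine-2-thiolate (C5H4NNaOS), DMAP (cat.), t-BuSH, THF, tungsten lamp, rt
Reagents that add atoms: none
Why: Barton radical decarboxylation: the thiohydroxamate ester fragments under visible light to a bridgehead radical that cannot invert within the bicycle and abstracts hydrogen from the thiol, so that H replaces the helper carboxyl with retention and the cis O/C=O relationship is kept.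

**Step 6**
Reactants: 11 (1S,4R)-5,8,8-trimethyl-2-oxabicyclo[2.2.2]oct-5-en-3-one
Product: 12 (1S,4R)-4-(hydroxymethyl)-3,5,5-trimethylcyclohex-2-en-1-ol
Conditions: LiAlH4, THF, 0 °C → rt
Reagents that add atoms: none
Why: hydride reduction of the lactone cleaves the temporary bridge to the primary alcohol at C7 and the secondary allylic alcohol at C3 without touching the isolated alkene; C3 and C6 are carried over unchanged.

**Step 7**
Reactants: 12 (1S,4R)-4-(hydroxymethyl)-3,5,5-trimethylcyclohex-2-en-1-ol
Product: 13 (1S,4R)-3,5,5-trimethyl-4-{[(1-phenyl-1H-tetrazol-5-yl)sulfanyl]methyl}cyclohex-2-en-1-ol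
Conditions: 1-phenyl-1H-tetrazole-5-thiol (1.05 equiv), PPh3, DIAD, THF, 0 °C
Reagents that add atoms: 1-phenyl-1H-tetrazole-5-thiol, Sc1nnnn1-c1ccccc1
Why: Mitsunobu thioetherification: with one equivalent of reagents at 0 °C the primary hydroxyl should be activated and displaced by the acidic tetrazolethiol in preference to the secondary one; C7 is a CH2 group, so no stereocentre is involved.

**Step 8**
Reactants: 13 (1S,4R)-3,5,5-trimethyl-4-{[(1-phenyl-1H-tetrazol-5-yl)sulfanyl]methyl}cyclohex-2-en-1-ol
Product: 14 5-({[(1R,4S)-4-{[tert-butyl(dimethyl)silyl]oxy}-2,6,6-trimethylcyclohex-2-en-1-yl]methyl}sulfanyl)-1-phenyl-1H-tetrazole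
Conditions: TBSCl, imidazole, DMF, rt
Reagents that add atoms: tert-butyldimethylsilyl chloride, CC(C)(C)[Si](C)(C)Cl
Why: standard silylation of the secondary allylic alcohol, which masks it against hydroxyl-directed epoxidation in step 9 and against alkoxide formation in step 10.

**Step 9**
Reactants: 14 5-({[(1R,4S)-4-{[tert-butyl(dimethyl)silyl]oxy}-2,6,6-trimethylcyclohex-2-en-1-yl]methyl}sulfanyl)-1-phenyl-1H-tetrazole
Product: 15 5-({[(1R,4S)-4-{[tert-butyl(dimethyl)silyl]oxy}-2,6,6-trimethylcyclohex-2-en-1-yl]methyl}sulfonyl)-1-phenyl-1H-tetrazole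
Conditions: (NH4)6Mo7O24·4H2O (10 mol %), 30 % aq. H2O2, EtOH, 0 °C → rt
Reagents that add atoms: hydrogen peroxide, OO
Why: molybdate-catalysed peroxide oxidation takes the sulfide through the sulfoxide to the sulfone and, with no free allylic hydroxyl present, should leave the hindered trisubstituted alkene and the silyl ether alone.

**Step 10**
Reactants: 15 5-({[(1R,4S)-4-{[tert-butyl(dimethyl)silyl]oxy}-2,6,6-trimethylcyclohex-2-en-1-yl]methyl}sulfonyl)-1-phenyl-1H-tetrazole; 16 crocetindialdehyde, (2E,4E,6E,8E,10E,12E,14E)-2,6,11,15-tetramethylhexadeca-2,4,6,8,10,12,14-heptaenedial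
Product: 17 (2E,4E,6E,8E,10E,12E,14E,16E)-17-[(1R,4S)-4-{[tert-butyl(dimethyl)silyl]oxy}-2,6,6-trimethylcyclohex-2-en-1-yl]-2,6,11,15-tetramethylheptadeca-2,4,6,8,10,12,14,16-octaenal
Conditions: 16 (3 equiv), KN(SiMe3)2 (1.1 equiv), THF/DME, −60 °C → rt, dark
Reagents that add atoms: none
Why: Julia–Kocienski olefination: the metalated phenyltetrazolyl sulfone adds to one aldehyde group of the dialdehyde used in excess, and Smiles rearrangement with loss of SO2 and tetrazololate forms C7=C8, the potassium counter-ion in an ether solvent and the branched sulfone favouring the anti adduct and hence the E alkene; the second aldehyde remains as C8' and the C6–H is not acidic enough to be touched.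

**Step 11**
Reactants: 17 the silyl ether of the target
Product: 18 (2E,4E,6E,8E,10E,12E,14E,16E)-17-[(1R,4S)-4-hydroxy-2,6,6-trimethylcyclohex-2-en-1-yl]-2,6,11,15-tetramethylheptadeca-2,4,6,8,10,12,14,16-octaenal, i.e. (3S,6R)-3-hydroxy-8'-apo-ε-caroten-8'-al
Conditions: Bu4NF, AcOH, THF, 0 °C → rt, dark
Reagents that add atoms: none
Why: fluoride-mediated desilylation buffered with acetic acid frees the allylic alcohol without strong acid, which would ionise the allylic C3–O bond, and without strong base, which could attack the polyenal.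

**Compound list**
1 | diallyl malonate | C=CCOC(=O)CC(=O)OCC=C | starting material
2 | acetone | CC(C)=O | starting material
3 | diallyl 2-(propan-2-ylidene)malonate | CC(C)=C(C(=O)OCC=C)C(=O)OCC=C | intermediate
4 | diallyl 2-[(3E)-4-(dimethylamino)but-3-en-2-ylidene]malonate (dienamine) | CN(C)/C=C/C(C)=C(C(=O)OCC=C)C(=O)OCC=C | intermediate (not isolated)
5 | prop-2-en-1-yl 4-methyl-2-oxo-2H-pyran-3-carboxylate | CC1=C(C(=O)OCC=C)C(=O)OC=C1 | intermediate
6 | isobutylene (2-methylpropene) | CC(C)=C | starting material
7 | prop-2-en-1-yl (1S,4R)-5,8,8-trimethyl-3-oxo-2-oxabicyclo[2.2.2]oct-5-ene-4-carboxylate | CC1=C[C@@H]2CC(C)(C)[C@@]1(C(=O)OCC=C)C(=O)O2 | intermediate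
8 | (1S,4R)-5,8,8-trimethyl-3-oxo-2-oxabicyclo[2.2.2]oct-5-ene-4-carboxylic acid | CC1=C[C@@H]2CC(C)(C)[C@@]1(C(=O)O)C(=O)O2 | intermediate
9 | (1S,4S)-5,8,8-trimethyl-3-oxo-2-oxabicyclo[2.2.2]oct-5-ene-4-carbonyl chloride | CC1=C[C@@H]2CC(C)(C)[C@@]1(C(Cl)=O)C(=O)O2 | intermediate (not isolated)
10 | 2-sulfanylidenepyridin-1(2H)-yl (1S,4S)-5,8,8-trimethyl-3-oxo-2-oxabicyclo[2.2.2]oct-5-ene-4-carboxylate (Barton ester) | CC1=C[C@@H]2CC(C)(C)[C@@]1(C(=O)On1ccccc1=S)C(=O)O2 | intermediate (not isolated)
11 | (1S,4R)-5,8,8-trimethyl-2-oxabicyclo[2.2.2]oct-5-en-3-one | CC1=C[C@@H]2CC(C)(C)[C@H]1C(=O)O2 | intermediate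
12 | (1S,4R)-4-(hydroxymethyl)-3,5,5-trimethylcyclohex-2-en-1-ol | CC1=C[C@@H](O)CC(C)(C)[C@H]1CO | intermediate
13 | (1S,4R)-3,5,5-trimethyl-4-{[(1-phenyl-1H-tetrazol-5-yl)sulfanyl]methyl}cyclohex-2-en-1-ol | CC1=C[C@@H](O)CC(C)(C)[C@H]1CSc1nnnn1-c1ccccc1 | intermediate
14 | 5-({[(1R,4S)-4-{[tert-butyl(dimethyl)silyl]oxy}-2,6,6-trimethylcyclohex-2-en-1-yl]methyl}sulfanyl)-1-phenyl-1H-tetrazole | CC1=C[C@@H](O[Si](C)(C)C(C)(C)C)CC(C)(C)[C@H]1CSc1nnnn1-c1ccccc1 | intermediate
15 | 5-({[(1R,4S)-4-{[tert-butyl(dimethyl)silyl]oxy}-2,6,6-trimethylcyclohex-2-en-1-yl]methyl}sulfonyl)-1-phenyl-1H-tetrazole | CC1=C[C@@H](O[Si](C)(C)C(C)(C)C)CC(C)(C)[C@H]1CS(=O)(=O)c1nnnn1-c1ccccc1 | intermediate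
16 | crocetindialdehyde, (2E,4E,6E,8E,10E,12E,14E)-2,6,11,15-tetramethylhexadeca-2,4,6,8,10,12,14-heptaenedial | O=C/C(C)=C/C=C/C(C)=C/C=C/C=C(C)/C=C/C=C(\C)C=O | starting material
17 | (2E,4E,6E,8E,10E,12E,14E,16E)-17-[(1R,4S)-4-{[tert-butyl(dimethyl)silyl]oxy}-2,6,6-trimethylcyclohex-2-en-1-yl]-2,6,11,15-tetramethylheptadeca-2,4,6,8,10,12,14,16-octaenal | CC1=C[C@@H](O[Si](C)(C)C(C)(C)C)CC(C)(C)[C@H]1/C=C/C(C)=C/C=C/C(C)=C/C=C/C=C(C)/C=C/C=C(\C)C=O | intermediate
18 | (2E,4E,6E,8E,10E,12E,14E,16E)-17-[(1R,4S)-4-hydroxy-2,6,6-trimethylcyclohex-2-en-1-yl]-2,6,11,15-tetramethylheptadeca-2,4,6,8,10,12,14,16-octaenal | CC1=C[C@@H](O)CC(C)(C)[C@H]1/C=C/C(C)=C/C=C/C(C)=C/C=C/C=C(C)/C=C/C=C(\C)C=O | target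

**Totals**
Total step count: 11. Longest linear sequence: 11 steps (1 and 2 to 18; 16 is purchased).

**Steps most likely to fail**

Step 3 (Proposed new method). The unactivated alkene may be too weak a 2π partner for the hindered 3,4-disubstituted pyranone. The stepwise pathway may end in proton loss from the tertiary cation (ene-type allylation) instead of closure to the two adjacent quaternary carbons. Isobutylene may oligomerise under acid initiation, and facial selectivity may be low. The fallback uses known chemistry only; it sets out from acetone 2 and comes back at diol 12, bypassing steps 1–6. Acetone 2 is self-condensed (Ba(OH)2, then acid-catalysed dehydration) to mesityl oxide F1, which is also purchasable. F1 and ethyl acetoacetate (CCOC(=O)CC(C)=O) undergo the classical Michael addition–aldol condensation (Robinson-type annulation; ZnCl2 with azeotropic removal of water, or NaOEt/EtOH) to racemic ethyl 2,6,6-trimethyl-4-oxocyclohex-2-ene-1-carboxylate F2. A reagent-controlled Corey–Bakshi–Shibata reduction ((R)-2-methyl-CBS-oxazaborolidine, BH3·SMe2, THF, −20 °C) is expected to reduce both enantiomers from the same carbonyl face to the (4S)-carbinols. These are the cis ester ethyl (1R,4S)-4-hydroxy-2,6,6-trimethylcyclohex-2-ene-1-carboxylate F3 and the trans ester ethyl (1S,4S)-4-hydroxy-2,6,6-trimethylcyclohex-2-ene-1-carboxylate F4, which are separated by chromatography. LiAlH4 reduction of F3 (THF, 0 °C) then gives diol 12. The cost is that half of the material is the unwanted diastereomer and that the ring closure becomes the routine aldol condensation.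

Step 7. The secondary allylic hydroxyl may be activated in competition (SN2 or SN2' thioether, elimination), the cis-1,4 hydroxyl may close an ether intramolecularly, or displacement at the branched C7 may be slow. The fallback sets out from diol 12 and comes back at sulfide 13, replacing the redox condensation by sulfonate activation and SN2 displacement. The primary hydroxyl is sulfonylated selectively (TsCl, pyridine, 0 °C) to [(1R,4S)-4-hydroxy-2,6,6-trimethylcyclohex-2-en-1-yl]methyl 4-methylbenzenesulfonate F5. F5 is then displaced with 1-phenyl-1H-tetrazole-5-thiol and K2CO3 in DMF at 50 °C, a base too weak to deprotonate the hydroxyl, to give 13.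

Step 10. E selectivity at C7=C8 may be incomplete because conjugated aldehydes erode the anti preference; the dialdehyde may be olefinated twice; and the branched sulfonyl anion may add slowly. The fallback sets out from sulfone 15 (with 16) and comes back at 17; it gives up kinetic control of the geometry in favour of thermodynamic control. The olefination is run for conversion only (LiN(SiMe3)2, THF, −78 °C → rt). The resulting E/Z mixture, which contains the (7Z)-isomer of the silyl ether F6, is equilibrated with catalytic iodine in hexane/CH2Cl2 under diffuse daylight at rt. The 7Z isomer is the congested one (ring C6 against the C9 methyl), so equilibration should funnel it to 17.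

**Further compounds**
F1 | step 3 | mesityl oxide (4-methylpent-3-en-2-one) | CC(C)=CC(C)=O
F2 | step 3 | ethyl (±)-2,6,6-trimethyl-4-oxocyclohex-2-ene-1-carboxylate | CCOC(=O)C1C(C)=CC(=O)CC1(C)C
F3 | step 3 | ethyl (1R,4S)-4-hydroxy-2,6,6-trimethylcyclohex-2-ene-1-carboxylate | CC1=C[C@@H](O)CC(C)(C)[C@H]1C(=O)OCC
F4 | step 3 | ethyl (1S,4S)-4-hydroxy-2,6,6-trimethylcyclohex-2-ene-1-carboxylate | CC1=C[C@@H](O)CC(C)(C)[C@@H]1C(=O)OCC
F5 | step 7 | [(1R,4S)-4-hydroxy-2,6,6-trimethylcyclohex-2-en-1-yl]methyl 4-methylbenzenesulfonate | CC1=C[C@@H](O)CC(C)(C)[C@H]1COS(=O)(=O)c1ccc(C)cc1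
F6 | step 10 | (2E,4E,6E,8E,10E,12E,14E,16Z)-17-[(1R,4S)-4-{[tert-butyl(dimethyl)silyl]oxy}-2,6,6-trimethylcyclohex-2-en-1-yl]-2,6,11,15-tetramethylheptadeca-2,4,6,8,10,12,14,16-octaenal | CC1=C[C@@H](O[Si](C)(C)C(C)(C)C)CC(C)(C)[C@H]1\C=C/C(C)=C/C=C/C(C)=C/C=C/C=C(C)/C=C/C=C(\C)C=O
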